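**Strategy.** Everything rests on making benzene ring A from open-chain atoms by a photochemical Wolff benzannulation. Irradiation of a 12-membered (R)-diazo enone lactone with (triisopropylsilyloxy)ethyne forms C4–C5, C1–C2, C3–C4 and C1–C6 in one operation and delivers the fully substituted arene. The step exploits the meta-dioxygenated ring A, whose oxygens on C1 and C3 flank unsubstituted C2: C1 is the ketene carbon, C2 and C3 come from the ynol ether. The precursor already holds the macrolactone (chain on C5 and ester on C6, cis) and, on diazo carbon C4, the (3S,4S)-butyrolactone that later becomes the methyl ketal joining the furan and pyran rings.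

Key step: step 13

Assumption: ring A is numbered C1 (OMe), C2 (H), C3 (ketal O), C4 (benzylic CH2), C5 (chain), C6 (lactone C=O); a lithium or potassium salt that is merely the deprotonated form of a numbered compound is treated as that compound; TIPS = triisopropylsilyl.

Step 1
Reactants: 1 tetrahydrofuran
Product: 3 triisopropyl(vinyloxy)silane, via lithium ethenolate 2 (not isolated)
Conditions: n-BuLi (hexanes), 1 as solvent, 35 °C; then TIPSOTf, −78 → 0 °C
Reagents that add atoms: triisopropylsilyl trifluoromethanesulfonate, CC(C)[Si](OS(=O)(=O)C(F)(F)F)(C(C)C)C(C)C; n-butyllithium, [Li]CCCC (lithium of 2 only)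
Why: α-Lithiation of tetrahydrofuran followed by (3+2) cycloreversion expels ethene and leaves the lithium enolate of acetaldehyde, which the hard silyl triflate should trap on oxygen (enolate O-silylation).

Step 2
Reactants: 3 triisopropyl(vinyloxy)silane
Product: 5 (Z)-(2-bromovinyloxy)triisopropylsilane, via dibromo ether 4 (not isolated)
Conditions: Br2, CH2Cl2, −78 °C; then Et3N, −78 → 20 °C
Reagents that add atoms: bromine, BrBr
Why: Bromine addition to the enol ether and dehydrobromination of the resulting α-bromo ether (addition–elimination, as used for alkyl 2-bromovinyl ethers) should give mainly the Z isomer; if bromide removes silicon instead, bromoacetaldehyde and TIPSBr recombine under Et3N to the same enol ether.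

Step 3
Reactants: 5 (Z)-(2-bromovinyloxy)triisopropylsilane
Product: 6 (triisopropylsilyloxy)ethyne
Conditions: LiN(i-Pr)2 (2.2 equiv), THF, −78 °C; then aq. NH4Cl, −78 °C
Reagents that add atoms: none
Why: Anti E2 dehydrobromination of the (Z)-2-halovinyl silyl ether (vinylic H trans to Br) is the elimination route to siloxyalkynes, and the second equivalent of base holds the product as its acetylide until the cold quench.

Step 4
Reactants: 7 oct-1-yne; 8 (S)-propylene oxide
Product: 9 (S)-undec-4-yn-2-ol
Conditions: n-BuLi, THF, −78 °C; BF3·OEt2; then 8, −78 °C; aq. NH4Cl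
Reagents that add atoms: none
Why: BF3-promoted opening of the epoxide by the lithium acetylide (Yamaguchi–Hirao alkynylation) is an SN2 attack at the CH2 terminus, so the (S) carbinol centre is carried over untouched.

Step 5
Reactants: 9 (S)-undec-4-yn-2-ol
Product: 10 (S)-undec-10-yn-2-ol
Conditions: KH (4 equiv), H2N(CH2)3NH2, 0 → 20 °C; then H2O
Reagents that add atoms: none
Why: Acetylene zipper isomerization moves the triple bond by reversible propargyl–allenyl proton shifts until it is trapped as the terminal acetylide, while migration toward C2 is blocked by the alkoxide, whose carbinol centre has no acidic hydrogen and keeps its configuration.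

Step 6
Reactants: 10 (S)-undec-10-yn-2-ol
Product: 11 (S)-11-hydroxydodec-2-ynoic acid
Conditions: n-BuLi (2.2 equiv), THF, −78 → 0 °C; CO2, −78 → 20 °C; aq. HCl
Reagents that add atoms: carbon dioxide, O=C=O
Why: Carboxylation of the lithium acetylide within the alkoxide–acetylide dianion gives the ynoic acid, and any carbonate formed at oxygen reverts on acidification.

Step 7
Reactants: 11 (S)-11-hydroxydodec-2-ynoic acid
Product: 12 (R)-12-methyl-1-oxacyclododec-3-yn-2-one
Conditions: PPh3, DIAD, toluene, slow addition of 11 (final 2 mM), 0 → 20 °C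
Reagents that add atoms: none
Why: Mitsunobu macrolactonization under high dilution lets the acidic ynoate displace the alkoxyphosphonium group in an SN2 step with inversion, turning the (S) carbinol into the (R) lactone centre without acyl activation that could isomerize the ynoate to an allenoate.

Step 8
Reactants: 12 (R)-12-methyl-1-oxacyclododec-3-yn-2-one
Product: 13 (12R,3E)-12-methyl-4-(trimethylstannyl)-1-oxacyclododec-3-en-2-one
Conditions: Me3SnSnMe3, MeLi, THF, −20 °C; CuBr·SMe2, −78 °C; then 12, MeOH, −78 °C
Reagents that add atoms: hexamethylditin, C[Sn](C)(C)[Sn](C)(C)C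
Why: Syn stannylcupration of the ynoate puts tin on the β carbon and copper on the α carbon from the same side, and methanol protonates the alkenylcopper at −78 °C before it can equilibrate, so chain and ester end up cis as the ring also demands.

Step 9
Reactants: 14 (S)-4-methyldihydrofuran-2(3H)-one; 15 tert-butyl acrylate
Product: 16 tert-butyl 3-[(3S,4S)-4-methyl-2-oxooxolan-3-yl]propanoate
Conditions: LiN(i-Pr)2 (1.05 equiv), THF, −78 °C; then 15 (0.95 equiv), −78 °C; AcOH quench
Reagents that add atoms: none
Why: Michael addition of the lactone lithium enolate to the acrylate takes place on the enolate face opposite the C4 methyl group, which should set C3 trans to it as (3S) by substrate control.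

Step 10
Reactants: 16 tert-butyl 3-[(3S,4S)-4-methyl-2-oxooxolan-3-yl]propanoate
Product: 17 3-[(3S,4S)-4-methyl-2-oxooxolan-3-yl]propanoic acid
Conditions: CF3CO2H, CH2Cl2, 20 °C
Reagents that add atoms: none
Why: Acidolysis of the tert-butyl ester (E1 loss of the tert-butyl cation as isobutene) leaves the γ-lactone and both stereocentres untouched.

Step 11
Reactants: 17 3-[(3S,4S)-4-methyl-2-oxooxolan-3-yl]propanoic acid; 13 (12R,3E)-12-methyl-4-(trimethylstannyl)-1-oxacyclododec-3-en-2-one
Product: 19 (12R,3E)-12-methyl-4-{3-[(3S,4S)-4-methyl-2-oxooxolan-3-yl]propanoyl}-1-oxacyclododec-3-en-2-one, via acid chloride 18 (not isolated)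
Conditions: (COCl)2, cat. DMF, CH2Cl2, 0 → 20 °C, evaporate; then 13, Pd2(dba)3 (2.5 mol %), P(2-furyl)3 (10 mol %), toluene, 60 °C
Reagents that add atoms: oxalyl chloride, ClC(=O)C(=O)Cl (chlorine of 18 only; nothing remains in 19)
Why: Stille acylation, in which zerovalent palladium inserts into the acyl chloride, the alkenyl group is transferred from tin with retention of geometry (the small trimethylstannyl group and the furylphosphine speed this for the hindered stannane) and reductive elimination gives the enone.

Step 12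
Reactants: 19 (12R,3E)-12-methyl-4-{3-[(3S,4S)-4-methyl-2-oxooxolan-3-yl]propanoyl}-1-oxacyclododec-3-en-2-one
Product: 21 (12R,3E)-4-{2-diazo-3-[(3S,4S)-4-methyl-2-oxooxolan-3-yl]propanoyl}-12-methyl-1-oxacyclododec-3-en-2-one, via trifluoroacetyl ketone 20 (not isolated)
Conditions: LiN(SiMe3)2 (1.1 equiv), THF, −78 °C; CF3CO2CH2CF3, −78 °C; aq. HCl work-up; then MsN3, Et3N, H2O (1 equiv), MeCN, 20 °C
Reagents that add atoms: methanesulfonyl azide, CS(=O)(=O)N=[N+]=[N-]; 2,2,2-trifluoroethyl trifluoroacetate, FC(F)(F)COC(=O)C(F)(F)F (trifluoroacetyl group of 20 only)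
Why: Detrifluoroacetylative diazo transfer, in which kinetic deprotonation at the only α-CH2 of the ketone (more acidic than either lactone) and Claisen trifluoroacetylation give a 1,3-diketone that the sulfonyl azide converts into the diazo ketone with retro-Claisen loss of the trifluoroacetyl group.

Step 13
Reactants: 21 (12R,3E)-4-{2-diazo-3-[(3S,4S)-4-methyl-2-oxooxolan-3-yl]propanoyl}-12-methyl-1-oxacyclododec-3-en-2-one; 6 (triisopropylsilyloxy)ethyne
Product: 26 (3R)-14-hydroxy-3-methyl-11-{[(3S,4S)-4-methyl-2-oxooxolan-3-yl]methyl}-12-(triisopropylsilyloxy)-3,4,5,6,7,8,9,10-octahydro-1H-2-benzoxacyclododecin-1-one, via vinylketene 22 (not isolated), via alkenylcyclobutenone 23 (not isolated), via dienylketene 24 (not isolated), via cyclohexadienone 25 (not isolated)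
Conditions: 6 (2.5 equiv), degassed ClCH2CH2Cl (0.05 M), hν (300 nm lamps, Pyrex), 20 °C; then 80 °C in the dark
Reagents that add atoms: none
Why: Excitation of 21 expels N2 and the alkenyl group shifts to the diazo carbon (Wolff rearrangement, new C4–C5 bond) to give vinylketene 22 with C1 as ketene carbon; the polarized ynol ether 6 adds across the ketene C=C in a (2+2) cycloaddition (C1–C2 and C3–C4) to cyclobutenone 23, which on warming opens by 4π electrocyclic cleavage of C1–C4 to dienylketene 24. Ring A then closes by thermal disrotatory 6π electrocyclization (C1–C6) and dienone 25 tautomerizes to the phenol, the whole being the photochemical Wolff form of the Danheiser benzannulation, which is established for diazo enones with siloxyalkynes. No lasting stereocenter is formed (those of 23 and 25 vanish on aromatization), and the three existing ones sit outside the reacting array under neutral, aprotic conditions. The step needs regioselectivity in the (2+2) addition, and the ynol ether supplies it: its unsubstituted carbon is the nucleophilic end and bonds to the electrophilic ketene carbon C1, so the silyloxy carbon becomes C3, the ketene oxygen becomes the free C1 hydroxyl and C2 stays unsubstituted. It also needs the C5=C6 geometry to hold, and the 12-membered ring secures it by keeping chain and ester cis, so that only H-6 points inward during the 6π closure and the ester cannot reach the ketene carbon to form a pyranone. The ester on C6 makes 22 more electrophilic, which should favour capture by 6 over dimerization.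

Step 14
Reactants: 26 (3R)-14-hydroxy-3-methyl-11-{[(3S,4S)-4-methyl-2-oxooxolan-3-yl]methyl}-12-(triisopropylsilyloxy)-3,4,5,6,7,8,9,10-octahydro-1H-2-benzoxacyclododecin-1-one
Product: 27 (3R)-14-methoxy-3-methyl-11-{[(3S,4S)-4-methyl-2-oxooxolan-3-yl]methyl}-12-(triisopropylsilyloxy)-3,4,5,6,7,8,9,10-octahydro-1H-2-benzoxacyclododecin-1-one
Conditions: CH3I, K2CO3, acetone, 50 °C
Reagents that add atoms: iodomethane, CI
Why: Williamson O-methylation of the hydrogen-bonded salicylate-type phenol, with a carbonate base too weak to enolize the lactone and no fluoride or alkoxide present to cleave the aryl silyl ether.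

Step 15
Reactants: 27 (3R)-14-methoxy-3-methyl-11-{[(3S,4S)-4-methyl-2-oxooxolan-3-yl]methyl}-12-(triisopropylsilyloxy)-3,4,5,6,7,8,9,10-octahydro-1H-2-benzoxacyclododecin-1-one
Product: 28 (3R)-11-{[(3S,4S)-2-hydroxy-2,4-dimethyloxolan-3-yl]methyl}-14-methoxy-3-methyl-12-(triisopropylsilyloxy)-3,4,5,6,7,8,9,10-octahydro-1H-2-benzoxacyclododecin-1-one (lactol, both anomers, in equilibrium with the open hydroxy ketone)
Conditions: MeLi (1.2 equiv), THF, −78 °C; AcOH quench at −78 °C
Reagents that add atoms: methyllithium, [Li]C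
Why: 1,2-Addition of methyllithium to the γ-lactone stops at the tetrahedral lithium lactolate, which is stable at −78 °C, while the macrolactone, a 2,6-disubstituted benzoate shielded on both sides, is not attacked.

Step 16
Reactants: 28 (3R)-11-{[(3S,4S)-2-hydroxy-2,4-dimethyloxolan-3-yl]methyl}-14-methoxy-3-methyl-12-(triisopropylsilyloxy)-3,4,5,6,7,8,9,10-octahydro-1H-2-benzoxacyclododecin-1-one
Product: 30 lasiodiplactone A, via phenol lactol 29 (not isolated)
Conditions: Bu4NF (1.1 equiv), AcOH (1.2 equiv), THF, 0 °C; then TsOH·H2O (1.5 equiv), 4 Å molecular sieves, 20 °C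
Reagents that add atoms: none
Why: Fluoride desilylation frees the C3 phenol and acid then ionizes the lactol to a cyclic oxocarbenium ion that the phenol captures (intramolecular ketalization, 6-exo closure of the pyran ring), the tether through C3′ delivering oxygen only to the face syn to the CH2 group so that the ketal carbon is set as the cis-fused (S) centre under thermodynamic control.

**Compound list**

1 | tetrahydrofuran | C1CCOC1 | starting material
2 | lithium ethenolate | [Li+].[O-]C=C | intermediate
3 | triisopropyl(vinyloxy)silane | C=CO[Si](C(C)C)(C(C)C)C(C)C | intermediate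
4 | dibromo ether: (1,2-dibromoethoxy)triisopropylsilane (racemic) | BrCC(Br)O[Si](C(C)C)(C(C)C)C(C)C | intermediate
5 | (Z)-(2-bromovinyloxy)triisopropylsilane | Br/C=C\O[Si](C(C)C)(C(C)C)C(C)C | intermediate
6 | (triisopropylsilyloxy)ethyne | C#CO[Si](C(C)C)(C(C)C)C(C)C | intermediate
7 | oct-1-yne | C#CCCCCCC | starting material
8 | (S)-propylene oxide | C[C@H]1CO1 | starting material
9 | (S)-undec-4-yn-2-ol | C[C@H](O)CC#CCCCCCC | intermediate
10 | (S)-undec-10-yn-2-ol | C[C@H](O)CCCCCCCC#C | intermediate
11 | (S)-11-hydroxydodec-2-ynoic acid | C[C@H](O)CCCCCCCC#CC(=O)O | intermediate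
12 | (R)-12-methyl-1-oxacyclododec-3-yn-2-one | C[C@@H]1CCCCCCCC#CC(=O)O1 | intermediate
13 | (12R,3E)-12-methyl-4-(trimethylstannyl)-1-oxacyclododec-3-en-2-one | C[C@@H]1CCCCCCC/C([Sn](C)(C)C)=C\C(=O)O1 | intermediate
14 | (S)-4-methyldihydrofuran-2(3H)-one | O=C1C[C@H](C)CO1 | starting material
15 | tert-butyl acrylate | C=CC(=O)OC(C)(C)C | starting material
16 | tert-butyl 3-[(3S,4S)-4-methyl-2-oxooxolan-3-yl]propanoate | CC(C)(C)OC(=O)CC[C@H]1[C@H](C)COC1=O | intermediate
17 | 3-[(3S,4S)-4-methyl-2-oxooxolan-3-yl]propanoic acid | OC(=O)CC[C@H]1[C@H](C)COC1=O | intermediate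
18 | acid chloride: 3-[(3S,4S)-4-methyl-2-oxooxolan-3-yl]propanoyl chloride | ClC(=O)CC[C@H]1[C@H](C)COC1=O | intermediate
19 | (12R,3E)-12-methyl-4-{3-[(3S,4S)-4-methyl-2-oxooxolan-3-yl]propanoyl}-1-oxacyclododec-3-en-2-one | C[C@@H]1CCCCCCC/C(C(=O)CC[C@H]2[C@H](C)COC2=O)=C\C(=O)O1 | intermediate
20 | trifluoroacetyl ketone: α′-trifluoroacetyl derivative of 19 (epimers at the new carbon, largely enolized) | C[C@@H]1CCCCCCC/C(C(=O)C(C[C@H]2[C@H](C)COC2=O)C(=O)C(F)(F)F)=C\C(=O)O1 | intermediate
21 | (12R,3E)-4-{2-diazo-3-[(3S,4S)-4-methyl-2-oxooxolan-3-yl]propanoyl}-12-methyl-1-oxacyclododec-3-en-2-one | C[C@@H]1CCCCCCC/C(C(=O)C(=[N+]=[N-])C[C@H]2[C@H](C)COC2=O)=C\C(=O)O1 | intermediate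
22 | vinylketene: macrocyclic enoate carrying O=C1=C4(CH2-lactone) on C5 | C[C@@H]1CCCCCCC/C(C(=C=O)C[C@H]2[C@H](C)COC2=O)=C\C(=O)O1 | intermediate
23 | alkenylcyclobutenone: 3-silyloxy-4-(lactonylmethyl)cyclobut-2-enone carrying the macrocyclic alkene on C4 (both epimers at C4) | C[C@@H]1CCCCCCC/C(C2(C[C@H]3[C@H](C)COC3=O)C(=O)C=C2O[Si](C(C)C)(C(C)C)C(C)C)=C\C(=O)O1 | intermediate
24 | dienylketene: O=C1=C2H–C3(OTIPS)=C4(CH2-lactone)–C5=C6 with C2 and C5 cis on C3=C4 | O=C=C/C(O[Si](C(C)C)(C(C)C)C(C)C)=C(C[C@H]2[C@H](C)COC2=O)\C3=C\C(=O)O[C@H](C)CCCCCCC3 | intermediate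
25 | cyclohexadienone: keto tautomer of 26 with sp3 C6 (both epimers) | O=C1C=C(O[Si](C(C)C)(C(C)C)C(C)C)C(C[C@H]3[C@H](C)COC3=O)=C2CCCCCCC[C@@H](C)OC(=O)C12 | intermediate
26 | (3R)-14-hydroxy-3-methyl-11-{[(3S,4S)-4-methyl-2-oxooxolan-3-yl]methyl}-12-(triisopropylsilyloxy)-3,4,5,6,7,8,9,10-octahydro-1H-2-benzoxacyclododecin-1-one | Oc1cc(O[Si](C(C)C)(C(C)C)C(C)C)c(C[C@H]3[C@H](C)COC3=O)c2c1C(=O)O[C@H](C)CCCCCCC2 | intermediate
27 | 14-methoxy analogue of 26 | COc1cc(O[Si](C(C)C)(C(C)C)C(C)C)c(C[C@H]3[C@H](C)COC3=O)c2c1C(=O)O[C@H](C)CCCCCCC2 | intermediate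
28 | lactol: (3R)-11-{[(3S,4S)-2-hydroxy-2,4-dimethyloxolan-3-yl]methyl}-14-methoxy-3-methyl-12-(triisopropylsilyloxy) macrolide (both anomers) | COc1cc(O[Si](C(C)C)(C(C)C)C(C)C)c(C[C@H]3[C@H](C)COC3(C)O)c2c1C(=O)O[C@H](C)CCCCCCC2 | intermediate
29 | phenol lactol: 12-hydroxy analogue of 28 | COc1cc(O)c(C[C@H]3[C@H](C)COC3(C)O)c2c1C(=O)O[C@H](C)CCCCCCC2 | intermediate
30 | lasiodiplactone A | COc1cc2c(c3c1C(=O)O[C@H](C)CCCCCCC3)C[C@H]1[C@H](C)CO[C@@]1(C)O2 | target

**Total step count:** 16 (three for the ynol ether, five for the stannyl macrolide, two for the side-chain acid, six from the coupling to the target).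

**Longest linear sequence:** 11 steps (steps 4–8, then 11–16).

**Steps most likely to fail**

1. Step 13. The ketene may not be captured cleanly under irradiation. The enoate may isomerize photochemically, the ynol ether or cyclobutenone 23 may be consumed by secondary photoreactions, or the ketocarbene may undergo hydrogen shift instead of rearranging. The fallback sets out from 21 and comes back at 22, and so at 26; it separates the light from the cycloaddition. Brief irradiation of 21 in wet THF gives, by Wolff rearrangement and hydration of the ketene, 2-[(12R,3E)-12-methyl-2-oxo-1-oxacyclododec-3-en-4-yl]-3-[(3S,4S)-4-methyl-2-oxooxolan-3-yl]propanoic acid F1. Oxalyl chloride converts it into 2-[(12R,3E)-12-methyl-2-oxo-1-oxacyclododec-3-en-4-yl]-3-[(3S,4S)-4-methyl-2-oxooxolan-3-yl]propanoyl chloride F2. Slow addition of F2 to 6 and Et3N in toluene at 80 °C generates 22 in the dark by dehydrochlorination, and 22 then runs thermally through 23–25 to 26.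

2. Step 11. Transfer of the hindered, electron-poor alkenyl group from tin to palladium may be too slow, so that decarbonylation of the acyl palladium species or protodestannylation takes over. The fallback sets out from 13 and 18 and comes back at 19; it reverses the polarity of the ketone-forming bond. Iodine converts 13 with retention into (12R,3E)-4-iodo-12-methyl-1-oxacyclododec-3-en-2-one F3. Acid chloride 18 is reduced with Bu3SnH and catalytic Pd(PPh3)4 to 3-[(3S,4S)-4-methyl-2-oxooxolan-3-yl]propanal F4. Nozaki–Hiyama–Kishi coupling (CrCl2, catalytic NiCl2, DMSO) joins F3 and F4 to (12R,3E)-4-{1-hydroxy-3-[(3S,4S)-4-methyl-2-oxooxolan-3-yl]propyl}-12-methyl-1-oxacyclododec-3-en-2-one F5 (both carbinol epimers), and Dess–Martin oxidation gives 19. The ring keeps the new carbinol trans to the ester, so no butenolide can form.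

3. Step 12. Under the lithium amide the keto enoate may suffer γ-deprotonation or enolate Michael addition to its doubly activated alkene instead of clean α′-acylation. The fallback sets out from 19 and comes back at 21; it activates the α′-CH2 without strong base. Condensation of 19 with tert-butoxybis(dimethylamino)methane in warm toluene gives the enaminone (12R,3E)-4-{2-[(dimethylamino)methylidene]-3-[(3S,4S)-4-methyl-2-oxooxolan-3-yl]propanoyl}-12-methyl-1-oxacyclododec-3-en-2-one F6. Diazo transfer from MsN3 to the enamine double bond of F6 then gives 21 with loss of the N-sulfonyl formamidine.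

**Further compounds**

F1 | step 13 | 2-[(12R,3E)-12-methyl-2-oxo-1-oxacyclododec-3-en-4-yl]-3-[(3S,4S)-4-methyl-2-oxooxolan-3-yl]propanoic acid (both C2 epimers) | C[C@@H]1CCCCCCC/C(C(C[C@H]2[C@H](C)COC2=O)C(=O)O)=C\C(=O)O1
F2 | step 13 | 2-[(12R,3E)-12-methyl-2-oxo-1-oxacyclododec-3-en-4-yl]-3-[(3S,4S)-4-methyl-2-oxooxolan-3-yl]propanoyl chloride | C[C@@H]1CCCCCCC/C(C(C[C@H]2[C@H](C)COC2=O)C(=O)Cl)=C\C(=O)O1
F3 | step 11 | (12R,3E)-4-iodo-12-methyl-1-oxacyclododec-3-en-2-one | C[C@@H]1CCCCCCC/C(I)=C\C(=O)O1
F4 | step 11 | 3-[(3S,4S)-4-methyl-2-oxooxolan-3-yl]propanal | O=CCC[C@H]1[C@H](C)COC1=O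
F5 | step 11 | (12R,3E)-4-{1-hydroxy-3-[(3S,4S)-4-methyl-2-oxooxolan-3-yl]propyl}-12-methyl-1-oxacyclododec-3-en-2-one (both carbinol epimers) | C[C@@H]1CCCCCCC/C(C(O)CC[C@H]2[C@H](C)COC2=O)=C\C(=O)O1
F6 | step 12 | (12R,3E)-4-{2-[(dimethylamino)methylidene]-3-[(3S,4S)-4-methyl-2-oxooxolan-3-yl]propanoyl}-12-methyl-1-oxacyclododec-3-en-2-one | C[C@@H]1CCCCCCC/C(C(=O)C(=CN(C)C)C[C@H]2[C@H](C)COC2=O)=C\C(=O)O1
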